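**Plan**
Retrosynthesis (decalin numbering: C1 side-chain carbon, C2 methylidene, C4a ring-fusion CH, C5 gem-dimethyl, C7 methoxy, C8a angular methyl): acid from a tert-butyl ester; methylidene from a C2 ketone; acetoxymethyl by Stille coupling on a Z enol triflate; side-chain β-keto ester from acrolein (Michael) and a diazoacetate (Roskamp) on bicyclic β-keto ester 14.
14 is cut at three C–C bonds at once: C6–C7 and C4a–C5, which release the CH2–CMe2 unit as isobutylene, and C1–C8a, which opens ring B to the acyclic acetal β-keto ester 10 (from 4,4-dimethoxybutan-2-one by HWE, reduction, bromide, acetoacetate dianion).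
Enabling feature: in ring A the methoxy carbon C7 and the quaternary C5 stand 1,3 across C6, and C5 is bonded to the ring-fusion CH C4a. This is the imprint of an O-methyl oxocarbenium ion adding to isobutylene, whose tertiary cation then attacks an E-trisubstituted alkene; the methylidene carbon C2 next to C1 is a masked ketone, i.e. a β-keto ester terminator.
Forward: chain assembly, then ring A and ring B in one operation, then the side chain at C1, methylenation, release of the acid.
Stereochemistry: C7 from the chiral acid; C4a and C8a relayed from C7 through the chair–chair transition state; C1 by axial protonation and equilibration after decarboxylation; the Z alkene from a chelated enolate and a stereoretentive coupling.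

Key step: step 5

Assumption: the sense of induction of the confined chiral acid in step 5 cannot be derived a priori; the route uses the catalyst antipode that gives the (7R)-methoxy centre, both antipodes being accessible.

Step 1
Reactants: 1 4,4-dimethoxybutan-2-one; 2 triethyl phosphonoacetate
Product: 4 ethyl (2E)-5,5-dimethoxy-3-methylpent-2-enoate, via sodium phosphonoacetate carbanion 3 (not isolated)
Conditions: NaH (1.0 equiv to 2), THF, 0 °C → rt; minor Z isomer removed by chromatography
Reagents that add atoms: none
Why: Horner–Wadsworth–Emmons olefination of the methyl ketone should favour the E enoate (ester trans to the larger CH2CH(OMe)2 group), the geometry needed later for the trans ring fusion.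

Step 2
Reactants: 4 ethyl (2E)-5,5-dimethoxy-3-methylpent-2-enoate
Product: 5 (2E)-5,5-dimethoxy-3-methylpent-2-en-1-ol
Conditions: DIBAL-H (2.2 equiv), CH2Cl2, −78 °C; Rochelle salt work-up
Reagents that add atoms: none
Why: Hydride 1,2-reduction of the enoate with DIBAL-H should give the allylic alcohol and leave the acetal and the alkene geometry untouched.

Step 3
Reactants: 5 (2E)-5,5-dimethoxy-3-methylpent-2-en-1-ol
Product: 7 (3E)-5-bromo-1,1-dimethoxy-3-methylpent-3-ene, via allylic mesylate 6 (not isolated)
Conditions: MsCl, Et3N, THF, −40 °C; then LiBr, THF, 0 °C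
Reagents that add atoms: lithium bromide, [Li+].[Br-]
Why: Mesylation followed by SN2 displacement with bromide runs under non-acidic conditions, so the acetal survives and the primary allylic bromide keeps its E geometry.

Step 4
Reactants: 7 (3E)-5-bromo-1,1-dimethoxy-3-methylpent-3-ene; 8 allyl acetoacetate
Product: 10 allyl (6E)-9,9-dimethoxy-7-methyl-3-oxonon-6-enoate, via acetoacetate dianion 9 (not isolated)
Conditions: 8, NaH, THF, 0 °C; n-BuLi, 0 °C; then 7, 0 °C → rt; aq. NH4Cl
Reagents that add atoms: none
Why: Weiler dianion alkylation: the more basic terminal carbanion of the acetoacetate dianion should displace the allylic bromide (SN2) and leave the β-keto ester free as the later terminator.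

Step 5
Reactants: 10 allyl (6E)-9,9-dimethoxy-7-methyl-3-oxonon-6-enoate; 11 2-methylpropene (isobutylene)
Product: 14 allyl (1S,4aR,7R,8aR)-7-methoxy-5,5,8a-trimethyl-2-oxodecahydronaphthalene-1-carboxylate, via oxocarbenium ion 12 (not isolated), via tertiary carbocation 13 (not isolated)
Conditions: confined chiral Brønsted acid of the imidodiphosphorimidate (IDPi) type (5 mol%), 11 (10 equiv), CH2Cl2, 5 Å MS, −60 → −30 °C
Reagents that add atoms: none
Why: Proposed new method: the acid ionises the acetal to an O-methyl oxocarbenium ion paired with the chiral anion; isobutylene adds through its CH2 terminus (Prins addition, C6–C7 bond) and the tertiary cation so formed attacks the E-trisubstituted alkene (C4a–C5 bond, ring A, 6-endo-trig), whose tertiary cation is taken by the enol carbon of the β-keto ester (C1–C8a bond, ring B, 6-endo-trig) with return of the proton to the catalyst. The closest known reaction types are acetal-initiated cation–olefin polycyclisations ending on a β-keto ester, the acid-promoted addition of acetals to 1,1-disubstituted alkenes, and asymmetric Prins reactions and polyene cyclisations under confined chiral acids; new is the bimolecular start, which makes the sequence a formal [4+2] annulation of a homoallylic oxocarbenium ion with an alkene. C7 is set by the chiral anion in the addition of isobutylene; C4a and C8a follow from it through the chair–chair transition state with the methoxy group equatorial (an axial one would clash with the future angular methyl and an axial methyl of C5) and anti addition across the E alkene, which should give the trans ring fusion; C1 is enolisable and settles with the ester equatorial. The step needs capture of the oxocarbenium ion by isobutylene before it isomerises into conjugation or meets another molecule of 10, and ring closure before a second isobutylene adds: within 10 no π-nucleophile can reach the oxocarbenium carbon without closing a three-, four- or eight-membered ring and the free β-keto ester is a weak intermolecular donor, so the excess external alkene should win the first event, while the six-membered chair closure should outrun bimolecular chain growth.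

Step 6
Reactants: 14 allyl (1S,4aR,7R,8aR)-7-methoxy-5,5,8a-trimethyl-2-oxodecahydronaphthalene-1-carboxylate; 15 acrolein
Product: 16 allyl (1S,4aR,7R,8aR)-7-methoxy-5,5,8a-trimethyl-2-oxo-1-(3-oxopropyl)decahydronaphthalene-1-carboxylate
Conditions: DBU (10 mol%), MeCN, −20 → 0 °C
Reagents that add atoms: none
Why: Michael addition of the β-keto ester, whose only acidic CH is C1, to acrolein; the acceptor should enter axially, anti to the angular methyl, but this centre is re-set in step 8 so either face serves.

Step 7
Reactants: 16 allyl (1S,4aR,7R,8aR)-7-methoxy-5,5,8a-trimethyl-2-oxo-1-(3-oxopropyl)decahydronaphthalene-1-carboxylate; 17 tert-butyl diazoacetate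
Product: 18 allyl (1S,4aR,7R,8aR)-1-(5-tert-butoxy-3,5-dioxopentyl)-7-methoxy-5,5,8a-trimethyl-2-oxodecahydronaphthalene-1-carboxylate
Conditions: SnCl2 (10 mol%), CH2Cl2, rt
Reagents that add atoms: none
Why: Roskamp reaction (Lewis acid-catalysed addition of the diazo ester to the aldehyde, 1,2-hydride shift, loss of N2) should convert only the aldehyde, not the hindered ketone, into the β-keto ester.

Step 8
Reactants: 18 allyl (1S,4aR,7R,8aR)-1-(5-tert-butoxy-3,5-dioxopentyl)-7-methoxy-5,5,8a-trimethyl-2-oxodecahydronaphthalene-1-carboxylate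
Product: 20 tert-butyl 5-[(1S,4aR,7R,8aR)-7-methoxy-5,5,8a-trimethyl-2-oxodecahydronaphthalen-1-yl]-3-oxopentanoate, via β-keto acid 19 (not isolated)
Conditions: Pd(OAc)2 (5 mol%), PPh3 (20 mol%), HCO2H, Et3N, THF, rt → 40 °C
Reagents that add atoms: none
Why: Palladium-catalysed deallylation with formate (Tsuji–Trost type hydrogenolysis) frees the β-keto acid, which decarboxylates; the enol should be protonated axially, anti to the angular methyl, and any minor epimer equilibrates under Et3N, so C1 ends with the side chain equatorial and cis to the angular methyl.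

Step 9
Reactants: 20 tert-butyl 5-[(1S,4aR,7R,8aR)-7-methoxy-5,5,8a-trimethyl-2-oxodecahydronaphthalen-1-yl]-3-oxopentanoate
Product: 22 tert-butyl (2Z)-5-[(1S,4aR,7R,8aR)-7-methoxy-5,5,8a-trimethyl-2-oxodecahydronaphthalen-1-yl]-3-(trifluoromethanesulfonyloxy)pent-2-enoate, via lithium Z-enolate 21 (not isolated)
Conditions: Tf2O, sat. aq. LiOH, toluene, 5 °C
Reagents that add atoms: trifluoromethanesulfonic anhydride, O=S(=O)(OS(=O)(=O)C(F)(F)F)C(F)(F)F
Why: O-Triflation of the lithium-chelated enolate of the β-keto ester (the only CH2 acidic enough for hydroxide) should give the Z enol triflate, triflate cis to the ester, which fixes the alkene geometry of the target.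

Step 10
Reactants: 23 (tributylstannyl)methanol
Product: 24 (tributylstannyl)methyl acetate
Conditions: Ac2O, pyridine, DMAP (cat.), CH2Cl2, 0 °C → rt
Reagents that add atoms: acetic anhydride, CC(=O)OC(C)=O
Why: DMAP-catalysed O-acetylation of the primary carbinol; the C–Sn bond is inert to these conditions.

Step 11
Reactants: 22 tert-butyl (2Z)-5-[(1S,4aR,7R,8aR)-7-methoxy-5,5,8a-trimethyl-2-oxodecahydronaphthalen-1-yl]-3-(trifluoromethanesulfonyloxy)pent-2-enoate; 24 (tributylstannyl)methyl acetate
Product: 25 tert-butyl (2Z)-3-(acetoxymethyl)-5-[(1S,4aR,7R,8aR)-7-methoxy-5,5,8a-trimethyl-2-oxodecahydronaphthalen-1-yl]pent-2-enoate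
Conditions: Pd2(dba)3 (5 mol%), AsPh3 (20 mol%), CuI (10 mol%), LiCl (3 equiv), NMP, 40–50 °C
Reagents that add atoms: none
Why: Stille coupling of the enol triflate with the α-oxygenated methylstannane proceeds with retention of alkene geometry, so the acetoxymethyl group should arrive cis to the ester.

Step 12
Reactants: 25 tert-butyl (2Z)-3-(acetoxymethyl)-5-[(1S,4aR,7R,8aR)-7-methoxy-5,5,8a-trimethyl-2-oxodecahydronaphthalen-1-yl]pent-2-enoate
Product: 26 tert-butyl (2Z)-3-(acetoxymethyl)-5-[(1R,4aR,7R,8aR)-7-methoxy-5,5,8a-trimethyl-2-methylidenedecahydronaphthalen-1-yl]pent-2-enoate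
Conditions: Zn, CH2Br2, TiCl4, THF (pre-formed reagent); then 25, CH2Cl2, 0 °C → rt
Reagents that add atoms: dibromomethane, BrCBr
Why: Takai–Lombardo methylenation is non-basic and selective for ketones over esters, so the hindered ring ketone should be converted without epimerising C1 or touching the acetate and the tert-butyl ester.

Step 13
Reactants: 26 tert-butyl (2Z)-3-(acetoxymethyl)-5-[(1R,4aR,7R,8aR)-7-methoxy-5,5,8a-trimethyl-2-methylidenedecahydronaphthalen-1-yl]pent-2-enoate
Product: 28 (2Z)-3-(acetoxymethyl)-5-[(1R,4aR,7R,8aR)-7-methoxy-5,5,8a-trimethyl-2-methylidenedecahydronaphthalen-1-yl]pent-2-enoic acid, via trimethylsilyl ester 27 (not isolated)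
Conditions: TMSOTf, 2,6-lutidine, CH2Cl2, 0 °C; then pH 5 aqueous work-up
Reagents that add atoms: none
Why: Silyl triflate-mediated cleavage of the tert-butyl ester (loss of isobutylene, then hydrolysis of the silyl ester) in buffered medium should spare the acid-sensitive exocyclic alkene, the allylic acetate and the methyl ether.

**Compound list**
1 | 4,4-dimethoxybutan-2-one | CC(=O)CC(OC)OC | starting material
2 | triethyl phosphonoacetate | CCOC(=O)CP(=O)(OCC)OCC | starting material
3 | sodium salt of the triethyl phosphonoacetate carbanion | CCOC(=O)[CH-]P(=O)(OCC)OCC.[Na+] | intermediate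
4 | ethyl (2E)-5,5-dimethoxy-3-methylpent-2-enoate | COC(OC)C/C(C)=C/C(=O)OCC | intermediate
5 | (2E)-5,5-dimethoxy-3-methylpent-2-en-1-ol | COC(OC)C/C(C)=C/CO | intermediate
6 | (2E)-5,5-dimethoxy-3-methylpent-2-en-1-yl methanesulfonate | COC(OC)C/C(C)=C/COS(C)(=O)=O | intermediate
7 | (3E)-5-bromo-1,1-dimethoxy-3-methylpent-3-ene | COC(OC)C/C(C)=C/CBr | intermediate
8 | allyl acetoacetate (prop-2-en-1-yl 3-oxobutanoate) | CC(=O)CC(=O)OCC=C | starting material
9 | sodium lithium dianion of allyl acetoacetate | [CH2-]C(=O)[CH-]C(=O)OCC=C.[Na+].[Li+] | intermediate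
10 | allyl (6E)-9,9-dimethoxy-7-methyl-3-oxonon-6-enoate | COC(OC)C/C(C)=C/CCC(=O)CC(=O)OCC=C | intermediate
11 | 2-methylpropene (isobutylene) | C=C(C)C | starting material
12 | O-methyl oxocarbenium ion from 10 by loss of methoxide | C[O+]=CC/C(C)=C/CCC(=O)CC(=O)OCC=C | intermediate
13 | open-chain tertiary carbocation, (R) at the methoxy carbon, Prins adduct of 12 and 11 | C[C+](C)C[C@@H](OC)C/C(C)=C/CCC(=O)CC(=O)OCC=C | intermediate
14 | allyl (1S,4aR,7R,8aR)-7-methoxy-5,5,8a-trimethyl-2-oxodecahydronaphthalene-1-carboxylate | O=C1CC[C@@H]2C(C)(C)C[C@@H](OC)C[C@@]2(C)[C@@H]1C(=O)OCC=C | intermediate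
15 | acrolein (prop-2-enal) | C=CC=O | starting material
16 | allyl (1S,4aR,7R,8aR)-7-methoxy-5,5,8a-trimethyl-2-oxo-1-(3-oxopropyl)decahydronaphthalene-1-carboxylate | O=C1CC[C@@H]2C(C)(C)C[C@@H](OC)C[C@@]2(C)[C@@]1(C(=O)OCC=C)CCC=O | intermediate
17 | tert-butyl diazoacetate | CC(C)(C)OC(=O)C=[N+]=[N-] | starting material
18 | allyl (1S,4aR,7R,8aR)-1-(5-tert-butoxy-3,5-dioxopentyl)-7-methoxy-5,5,8a-trimethyl-2-oxodecahydronaphthalene-1-carboxylate | O=C1CC[C@@H]2C(C)(C)C[C@@H](OC)C[C@@]2(C)[C@@]1(C(=O)OCC=C)CCC(=O)CC(=O)OC(C)(C)C | intermediate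
19 | (1S,4aR,7R,8aR)-1-(5-tert-butoxy-3,5-dioxopentyl)-7-methoxy-5,5,8a-trimethyl-2-oxodecahydronaphthalene-1-carboxylic acid | O=C1CC[C@@H]2C(C)(C)C[C@@H](OC)C[C@@]2(C)[C@@]1(C(=O)O)CCC(=O)CC(=O)OC(C)(C)C | intermediate
20 | tert-butyl 5-[(1S,4aR,7R,8aR)-7-methoxy-5,5,8a-trimethyl-2-oxodecahydronaphthalen-1-yl]-3-oxopentanoate | O=C1CC[C@@H]2C(C)(C)C[C@@H](OC)C[C@@]2(C)[C@@H]1CCC(=O)CC(=O)OC(C)(C)C | intermediate
21 | lithium (Z)-enolate of 20 at the side-chain β-keto ester | O=C1CC[C@@H]2C(C)(C)C[C@@H](OC)C[C@@]2(C)[C@@H]1CC/C([O-])=C/C(=O)OC(C)(C)C.[Li+] | intermediate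
22 | tert-butyl (2Z)-5-[(1S,4aR,7R,8aR)-7-methoxy-5,5,8a-trimethyl-2-oxodecahydronaphthalen-1-yl]-3-(trifluoromethanesulfonyloxy)pent-2-enoate | O=C1CC[C@@H]2C(C)(C)C[C@@H](OC)C[C@@]2(C)[C@@H]1CC/C(OS(=O)(=O)C(F)(F)F)=C/C(=O)OC(C)(C)C | intermediate
23 | (tributylstannyl)methanol | CCCC[Sn](CCCC)(CCCC)CO | starting material
24 | (tributylstannyl)methyl acetate | CCCC[Sn](CCCC)(CCCC)COC(C)=O | intermediate
25 | tert-butyl (2Z)-3-(acetoxymethyl)-5-[(1S,4aR,7R,8aR)-7-methoxy-5,5,8a-trimethyl-2-oxodecahydronaphthalen-1-yl]pent-2-enoate | O=C1CC[C@@H]2C(C)(C)C[C@@H](OC)C[C@@]2(C)[C@@H]1CC/C(COC(C)=O)=C/C(=O)OC(C)(C)C | intermediate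
26 | tert-butyl (2Z)-3-(acetoxymethyl)-5-[(1R,4aR,7R,8aR)-7-methoxy-5,5,8a-trimethyl-2-methylidenedecahydronaphthalen-1-yl]pent-2-enoate | C=C1CC[C@@H]2C(C)(C)C[C@@H](OC)C[C@@]2(C)[C@@H]1CC/C(COC(C)=O)=C/C(=O)OC(C)(C)C | intermediate
27 | trimethylsilyl (2Z)-3-(acetoxymethyl)-5-[(1R,4aR,7R,8aR)-7-methoxy-5,5,8a-trimethyl-2-methylidenedecahydronaphthalen-1-yl]pent-2-enoate | C=C1CC[C@@H]2C(C)(C)C[C@@H](OC)C[C@@]2(C)[C@@H]1CC/C(COC(C)=O)=C/C(=O)O[Si](C)(C)C | intermediate
28 | (2Z)-3-(acetoxymethyl)-5-[(1R,4aR,7R,8aR)-7-methoxy-5,5,8a-trimethyl-2-methylidenedecahydronaphthalen-1-yl]pent-2-enoic acid | C=C1CC[C@@H]2C(C)(C)C[C@@H](OC)C[C@@]2(C)[C@@H]1CC/C(=C/C(=O)O)COC(C)=O | target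

Total step count: 13. Longest linear sequence: 12 (steps 1–9 and 11–13; step 10 is a one-step side branch).

**Steps most likely to fail**

Step 5 (proposed new method). What may go wrong: chain growth by further isobutylene at the tertiary cation, isomerisation of the β,γ-unsaturated oxocarbenium ion into conjugation before capture, termination through the enol oxygen instead of carbon, or weak facial control by the chiral anion. The fallback sets out from 10 and returns at 14, and uses only known reactions. Mild acetal hydrolysis (PPTS, wet acetone, 0 °C) should give allyl (6E)-7-methyl-3,9-dioxonon-6-enoate F1, used at once. Brown methallylation (B-methallyldiisopinocampheylborane, the antipode that gives the R carbinol, Et2O, −78 °C, NaBO3 work-up) should give allyl (6E,9R)-9-hydroxy-7,11-dimethyl-3-oxododeca-6,11-dienoate F2. O-Methylation with Me3OBF4 and proton sponge should give allyl (6E,9R)-9-methoxy-7,11-dimethyl-3-oxododeca-6,11-dienoate F3. SnCl4 in CH2Cl2 (−78 → 0 °C) then protonates the 1,1-disubstituted alkene to the same tertiary cation as 13 and the β-keto ester-terminated chair–chair cyclisation should give 14, the two bonds now being made in separate steps.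

Step 6. What may go wrong: slow conjugate addition at the ring carbon flanked by the quaternary centre, polymerisation of acrolein, or intramolecular aldol closure of the keto aldehyde to a bridged ketol.

Step 11. What may go wrong: sluggish transfer of the acyloxymethyl group from tin with competing butyl transfer, and ionisation of the allylic acetate of the product by Pd(0) with loss of alkene geometry. The fallback sets out from 22 and returns at 25, and moves the acetylation behind the coupling. Stille hydroxymethylation with 23 itself (Pd(PPh3)4, LiCl, dioxane, 60 °C) should give tert-butyl (2Z)-3-(hydroxymethyl)-5-[(1S,4aR,7R,8aR)-7-methoxy-5,5,8a-trimethyl-2-oxodecahydronaphthalen-1-yl]pent-2-enoate F4, whose tert-butyl ester resists lactonisation. Immediate acetylation (Ac2O, pyridine, DMAP, 0 °C) gives 25, and step 10 is then not needed.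

**Further compounds**
F1 | step 5 | allyl (6E)-7-methyl-3,9-dioxonon-6-enoate | O=CC/C(C)=C/CCC(=O)CC(=O)OCC=C
F2 | step 5 | allyl (6E,9R)-9-hydroxy-7,11-dimethyl-3-oxododeca-6,11-dienoate | C=C(C)C[C@@H](O)C/C(C)=C/CCC(=O)CC(=O)OCC=C
F3 | step 5 | allyl (6E,9R)-9-methoxy-7,11-dimethyl-3-oxododeca-6,11-dienoate | C=C(C)C[C@@H](OC)C/C(C)=C/CCC(=O)CC(=O)OCC=C
F4 | step 11 | tert-butyl (2Z)-3-(hydroxymethyl)-5-[(1S,4aR,7R,8aR)-7-methoxy-5,5,8a-trimethyl-2-oxodecahydronaphthalen-1-yl]pent-2-enoate | O=C1CC[C@@H]2C(C)(C)C[C@@H](OC)C[C@@]2(C)[C@@H]1CC/C(CO)=C/C(=O)OC(C)(C)C
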